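The pyran ring is closed last by making the aryl–oxygen bond O1–C8a on a ring A that still carries hydrogen at C8a. The step exploits the free C7 hydroxyl of ring A, which lies para to C4a: PhI(OAc)2 dearomatises this phenol to a p-quinol, so that C8a, meta to the hydroxyl and inert in the arene, becomes an enone β-carbon. The side-chain primary alcohol adds there (6-exo oxa-Michael) and acid-driven loss of water restores ring A; the same acid frees the ring B phenol. The precursor is an open-chain (R)-2,3-diarylpropan-1-ol, assembled by Evans alkylation of a ring B arylacetyl imide with a ring A benzyl bromide.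

Key step: step 12

Remark on the chemistry: atoms are numbered as in chroman (O1, C2, C3, C4, C4a, C5 to C8, C8a; ring A is the benzo ring, ring C the pyran ring, ring B the pendant aryl). The stereodescriptor in the target SMILES corresponds to (3R), and the route is planned for that enantiomer.

Step 1
Reactants: 1 2,4-dihydroxybenzaldehyde; 2 prenyl bromide
Product: 3 2,4-dihydroxy-3-(3-methylbut-2-en-1-yl)benzaldehyde
Conditions: KOH, H2O, 0 °C → rt
Reagents that add atoms: none
Why: C-alkylation of the ambident resorcinol-type phenoxide in water should occur mainly at C3, the doubly activated carbon between the two oxygens, and the C5 and O-alkylated isomers are removed by chromatography.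

Step 2
Reactants: 3 2,4-dihydroxy-3-(3-methylbut-2-en-1-yl)benzaldehyde
Product: 4 4-formyl-3-hydroxy-2-(3-methylbut-2-en-1-yl)phenyl pivalate
Conditions: PivCl, Et3N, CH2Cl2, 0 °C
Reagents that add atoms: pivaloyl chloride, CC(C)(C)C(Cl)=O
Why: Selective O-acylation, because the 2-hydroxyl is locked in a hydrogen bond to the formyl group and the more acidic 4-hydroxyl alone should be esterified.

Step 3
Reactants: 4 4-formyl-3-hydroxy-2-(3-methylbut-2-en-1-yl)phenyl pivalate
Product: 5 4-formyl-3-methoxy-2-(3-methylbut-2-en-1-yl)phenyl pivalate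
Conditions: MeI, K2CO3, DMF, rt
Reagents that add atoms: iodomethane, CI
Why: Williamson ether synthesis on the remaining chelated phenol, under which the hindered pivalate should survive in dry DMF.

Step 4
Reactants: 5 4-formyl-3-methoxy-2-(3-methylbut-2-en-1-yl)phenyl pivalate
Product: 6 4-(hydroxymethyl)-3-methoxy-2-(3-methylbut-2-en-1-yl)phenyl pivalate
Conditions: NaBH4, MeOH/THF, 0 °C
Reagents that add atoms: none
Why: Borohydride reduction of the aldehyde at 0 °C should leave the aryl pivalate and the trisubstituted alkene untouched.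

Step 5
Reactants: 6 4-(hydroxymethyl)-3-methoxy-2-(3-methylbut-2-en-1-yl)phenyl pivalate
Product: 7 4-(bromomethyl)-3-methoxy-2-(3-methylbut-2-en-1-yl)phenyl pivalate
Conditions: CBr4, PPh3, CH2Cl2, 0 °C
Reagents that add atoms: carbon tetrabromide, BrC(Br)(Br)Br
Why: The Appel reaction converts the benzylic alcohol into the bromide under neutral conditions that spare the prenyl alkene and the ester.

Step 6
Reactants: 8 4-bromo-3-methoxyphenol
Product: 9 1-bromo-2-methoxy-4-(methoxymethoxy)benzene
Conditions: MOMCl, i-Pr2NEt, CH2Cl2, 0 °C → rt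
Reagents that add atoms: chloromethyl methyl ether, COCCl
Why: O-Alkylation of the phenol gives a MOM acetal that withstands the basic, hydride and oxidative steps and is removed by the acid stage of step 12.

Step 7
Reactants: 9 1-bromo-2-methoxy-4-(methoxymethoxy)benzene; 10 (2-ethoxy-2-oxoethyl)zinc bromide
Product: 11 ethyl 2-[2-methoxy-4-(methoxymethoxy)phenyl]acetate
Conditions: Pd(dba)2 (2 mol %), P(t-Bu)3 (2 mol %), THF, rt → 50 °C
Reagents that add atoms: none
Why: Palladium-catalysed α-arylation of a zinc ester enolate (Negishi-type coupling of a Reformatsky reagent) needs no strong base and should tolerate the electron-rich, ortho-substituted aryl bromide.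

Step 8
Reactants: 11 ethyl 2-[2-methoxy-4-(methoxymethoxy)phenyl]acetate
Product: 12 2-[2-methoxy-4-(methoxymethoxy)phenyl]acetic acid
Conditions: LiOH·H2O, THF/MeOH/H2O, rt; then 1 M HCl to pH 3, 0 °C
Reagents that add atoms: lithium hydroxide, [Li+].[OH-]
Why: Ester saponification, to which the MOM acetal is inert, followed by a brief cold acidification that it should also survive.

Step 9
Reactants: 12 2-[2-methoxy-4-(methoxymethoxy)phenyl]acetic acid; 13 (R)-4-benzyloxazolidin-2-one
Product: 15 (R)-4-benzyl-3-{2-[2-methoxy-4-(methoxymethoxy)phenyl]acetyl}oxazolidin-2-one, via mixed pivalic anhydride 14 (not isolated)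
Conditions: PivCl, Et3N, THF, −20 °C; then LiCl, 13, −20 °C → rt
Reagents that add atoms: none
Why: N-Acylation of the Evans oxazolidinone through the mixed pivalic anhydride, which should be attacked at the less hindered arylacetyl carbonyl.

Step 10
Reactants: 15 (R)-4-benzyl-3-{2-[2-methoxy-4-(methoxymethoxy)phenyl]acetyl}oxazolidin-2-one; 7 4-(bromomethyl)-3-methoxy-2-(3-methylbut-2-en-1-yl)phenyl pivalate
Product: 17 (R)-4-benzyl-3-{(2R)-2-[2-methoxy-4-(methoxymethoxy)phenyl]-3-[2-methoxy-3-(3-methylbut-2-en-1-yl)-4-(pivaloyloxy)phenyl]propanoyl}oxazolidin-2-one, via sodium Z-enolate 16 (not isolated)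
Conditions: NaN(SiMe3)2, THF, −78 °C; then 7, −78 → −40 °C
Reagents that add atoms: none
Why: Evans asymmetric alkylation, in which the chelated sodium (Z)-enolate 16 should be benzylated on the face opposite the C4 benzyl group of the (R)-auxiliary, setting the (R) configuration of the future C3.

Step 11
Reactants: 17 (R)-4-benzyl-3-{(2R)-2-[2-methoxy-4-(methoxymethoxy)phenyl]-3-[2-methoxy-3-(3-methylbut-2-en-1-yl)-4-(pivaloyloxy)phenyl]propanoyl}oxazolidin-2-one
Product: 18 4-{(2R)-3-hydroxy-2-[2-methoxy-4-(methoxymethoxy)phenyl]propyl}-3-methoxy-2-(3-methylbut-2-en-1-yl)phenol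
Conditions: LiAlH4, THF, 0 °C
Reagents that add atoms: none
Why: Hydride reduction should cleave the N-acyl oxazolidinone to the primary alcohol and the aryl pivalate to the free C7 phenol in one flask, with the stereocentre retained because reduction is faster than enolisation at 0 °C.

Step 12
Reactants: 18 4-{(2R)-3-hydroxy-2-[2-methoxy-4-(methoxymethoxy)phenyl]propyl}-3-methoxy-2-(3-methylbut-2-en-1-yl)phenol
Product: 22 (3R)-3-(4-hydroxy-2-methoxyphenyl)-5-methoxy-6-(3-methylbut-2-en-1-yl)chroman-7-ol, via p-quinol 19 (not isolated), via oxa-Michael adduct 20 (not isolated), via MOM-protected isoflavan 21 (not isolated)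
Conditions: PhI(OAc)2 (1.05 equiv), MeCN/H2O (4:1), 0 °C; then TsOH·H2O, MeOH, 50 °C
Reagents that add atoms: none
Why: Proposed new method: PhI(OAc)2 should oxidise the only free phenol (ring A, C7–OH) to a phenoxonium ion that water captures at the para carbon C4a to give p-quinol 19, in which C8a has become the β-carbon of the C7 enone; under TsOH the primary hydroxyl should add there in a 6-exo-trig oxa-Michael closure (O1–C8a, ring C) to give 20, enolisation of 20 towards C8 makes the tertiary C4a–OH doubly allylic so that it ionises, and loss of the C8a proton from the resulting arenium ion restores ring A as 21 before the acid cleaves the MOM acetal. The closest known reaction types are the oxidative dearomatisation of p-alkylphenols to p-quinols, the acid-catalysed intramolecular oxa-Michael addition of hydroxyalkyl p-quinols and the acid-mediated dehydrative aromatisation of 4-hydroxycyclohex-2-enones; their telescoped use to forge an aryl–oxygen bond meta to a phenol hydroxyl in a ring closure is not established. No stereocentre is created in the product: the transient centres at C4a and C8a are erased on aromatisation, and C3, remote from every reacting site, keeps its R configuration. The step needs site selectivity in the oxidation, secured because ring B is masked as its MOM ether and the tethered oxygen cannot reach C4a without forming an oxetane, and regioselectivity in the conjugate addition, secured because C8a is an unsubstituted enone carbon whereas C5 is a tetrasubstituted vinylogous-ester carbon whose exchange with alcohols is reversible and degenerate in MeOH and whose adduct cannot aromatise. The acid stage is kept mild so that the C6 prenyl group should not cyclise onto the C7 hydroxyl.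

Compound list
1 | 2,4-dihydroxybenzaldehyde | O=Cc1ccc(O)cc1O | starting material
2 | prenyl bromide (1-bromo-3-methylbut-2-ene) | CC(C)=CCBr | starting material
3 | 2,4-dihydroxy-3-(3-methylbut-2-en-1-yl)benzaldehyde | O=Cc1ccc(O)c(CC=C(C)C)c1O | intermediate
4 | 4-formyl-3-hydroxy-2-(3-methylbut-2-en-1-yl)phenyl pivalate | O=Cc1ccc(OC(=O)C(C)(C)C)c(CC=C(C)C)c1O | intermediate
5 | 4-formyl-3-methoxy-2-(3-methylbut-2-en-1-yl)phenyl pivalate | O=Cc1ccc(OC(=O)C(C)(C)C)c(CC=C(C)C)c1OC | intermediate
6 | 4-(hydroxymethyl)-3-methoxy-2-(3-methylbut-2-en-1-yl)phenyl pivalate | OCc1ccc(OC(=O)C(C)(C)C)c(CC=C(C)C)c1OC | intermediate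
7 | 4-(bromomethyl)-3-methoxy-2-(3-methylbut-2-en-1-yl)phenyl pivalate | BrCc1ccc(OC(=O)C(C)(C)C)c(CC=C(C)C)c1OC | intermediate
8 | 4-bromo-3-methoxyphenol | COc1cc(O)ccc1Br | starting material
9 | 1-bromo-2-methoxy-4-(methoxymethoxy)benzene | COCOc1ccc(Br)c(OC)c1 | intermediate
10 | (2-ethoxy-2-oxoethyl)zinc bromide (Reformatsky reagent of ethyl bromoacetate, commercial solution) | CCOC(=O)C[Zn]Br | starting material
11 | ethyl 2-[2-methoxy-4-(methoxymethoxy)phenyl]acetate | CCOC(=O)Cc1ccc(OCOC)cc1OC | intermediate
12 | 2-[2-methoxy-4-(methoxymethoxy)phenyl]acetic acid | OC(=O)Cc1ccc(OCOC)cc1OC | intermediate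
13 | (R)-4-benzyloxazolidin-2-one | O=C1N[C@H](Cc2ccccc2)CO1 | starting material
14 | 2-[2-methoxy-4-(methoxymethoxy)phenyl]acetic pivalic anhydride (formed in the flask, not isolated) | CC(C)(C)C(=O)OC(=O)Cc1ccc(OCOC)cc1OC | intermediate
15 | (R)-4-benzyl-3-{2-[2-methoxy-4-(methoxymethoxy)phenyl]acetyl}oxazolidin-2-one | COCOc1ccc(CC(=O)N2[C@H](Cc3ccccc3)COC2=O)c(OC)c1 | intermediate
16 | sodium (Z)-enolate of 15 (formed in the flask, not isolated) | COCOc1ccc(/C=C(\[O-])N2[C@H](Cc3ccccc3)COC2=O)c(OC)c1.[Na+] | intermediate
17 | (R)-4-benzyl-3-{(2R)-2-[2-methoxy-4-(methoxymethoxy)phenyl]-3-[2-methoxy-3-(3-methylbut-2-en-1-yl)-4-(pivaloyloxy)phenyl]propanoyl}oxazolidin-2-one | COc1cc(OCOC)ccc1[C@H](C(=O)N1[C@H](Cc2ccccc2)COC1=O)Cc1ccc(OC(=O)C(C)(C)C)c(CC=C(C)C)c1OC | intermediate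
18 | 4-{(2R)-3-hydroxy-2-[2-methoxy-4-(methoxymethoxy)phenyl]propyl}-3-methoxy-2-(3-methylbut-2-en-1-yl)phenol | COc1cc(OCOC)ccc1[C@H](CO)Cc1ccc(O)c(CC=C(C)C)c1OC | intermediate
19 | 4-hydroxy-4-{(2R)-3-hydroxy-2-[2-methoxy-4-(methoxymethoxy)phenyl]propyl}-3-methoxy-2-(3-methylbut-2-en-1-yl)cyclohexa-2,5-dien-1-one, p-quinol, both epimers at the carbinol carbon C4a (formed in the flask, not isolated) | COc1cc(OCOC)ccc1[C@H](CO)CC1(O)C=CC(=O)C(CC=C(C)C)=C1OC | intermediate
20 | (3R)-4a-hydroxy-5-methoxy-3-[2-methoxy-4-(methoxymethoxy)phenyl]-6-(3-methylbut-2-en-1-yl)-2,3,4,4a,8,8a-hexahydro-7H-chromen-7-one, oxa-Michael adduct, C4a and C8a not defined (formed in the flask, not isolated) | COc1cc(OCOC)ccc1[C@@H]1COC2CC(=O)C(CC=C(C)C)=C(OC)C2(O)C1 | intermediate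
21 | (3R)-5-methoxy-3-[2-methoxy-4-(methoxymethoxy)phenyl]-6-(3-methylbut-2-en-1-yl)chroman-7-ol (formed in the flask, not isolated) | COc1cc(OCOC)ccc1[C@@H]1COc2cc(O)c(CC=C(C)C)c(OC)c2C1 | intermediate
22 | (3R)-3-(4-hydroxy-2-methoxyphenyl)-5-methoxy-6-(3-methylbut-2-en-1-yl)chroman-7-ol | COc1cc(O)ccc1[C@@H]1COc2cc(O)c(CC=C(C)C)c(OC)c2C1 | target

Total step count: 12 (ring A fragment steps 1 to 5, ring B fragment steps 6 to 9, union and end game steps 10 to 12).
Longest linear sequence: 8 steps (steps 1, 2, 3, 4, 5, 10, 11, 12).

Steps most likely to fail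

1. Step 12 (bears the label "Proposed new method:").
   - What may go wrong: the phenoxonium ion or the hypervalent iodine reagent may engage the neighbouring prenyl alkene. In the acid stage the prenyl group may cyclise onto the C7 hydroxyl, the p-quinol may undergo a 1,2-shift (dienone–phenol rearrangement) faster than conjugate addition, or the hydroxyl may add at C5 and stall there.
   - Fallback: known reactions, run stepwise with isolation, setting out from 18. Oxidation with PhI(OAc)2 in MeCN/H2O at 0 °C and direct chromatography should give p-quinol 19. Catalytic K2CO3 in MeCN at rt should then close the ring by base-mediated oxa-Michael addition, kinetically confined to the unsubstituted enone carbon C8a, to give 20. The tertiary C4a hydroxyl of 20 is removed without acid by the Burgess reagent (methyl N-(triethylammoniosulfonyl)carbamate, benzene, 50 °C). This is a thermal syn-elimination, and its alkene is a tautomer of phenol 21 whichever β-hydrogen is lost. The fallback comes back to the route at 21, which HCl in MeOH at rt should convert into 22. No compound outside the compound list is made (F0).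

2. Step 1.
   - What may go wrong: alkylation of the ambident phenoxide may be spread over C3, C5 and the two oxygens, so that little of the C3 isomer is obtained.
   - Fallback: it sets out from 1. O-Alkylation of the free 4-hydroxyl with 3-chloro-3-methylbut-1-yne (K2CO3, KI, CuI cat., acetone, reflux) should give 2-hydroxy-4-[(2-methylbut-3-yn-2-yl)oxy]benzaldehyde F1. Semihydrogenation (H2, Pd/CaCO3 poisoned with Pb(OAc)2, quinoline, EtOAc) should give 2-hydroxy-4-[(2-methylbut-3-en-2-yl)oxy]benzaldehyde F2. Aromatic Claisen rearrangement (N,N-diethylaniline, 130 °C) then delivers the allyl unit, with allylic inversion, to C3, the ortho carbon favoured by the bond fixation of the chelated 2-hydroxybenzaldehyde. The fallback comes back to the route at 3.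

3. Step 11.
   - What may go wrong: basic aluminium alkoxides may epimerise the α-aryl stereocentre before reduction is complete, or hydride may open the oxazolidinone ring instead of cleaving the exocyclic acyl group.
   - Fallback: it sets out from 17. LiBH4 with one equivalent of H2O in Et2O at 0 °C should cleave only the imide and give 4-{(2R)-3-hydroxy-2-[2-methoxy-4-(methoxymethoxy)phenyl]propyl}-3-methoxy-2-(3-methylbut-2-en-1-yl)phenyl pivalate F3. Transesterification with K2CO3 in MeOH at rt then removes the pivalate, and the fallback comes back to the route at 18.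

Further compounds
F0 | step 12 | none | none
F1 | step 1 | 2-hydroxy-4-[(2-methylbut-3-yn-2-yl)oxy]benzaldehyde | O=Cc1ccc(OC(C)(C)C#C)cc1O
F2 | step 1 | 2-hydroxy-4-[(2-methylbut-3-en-2-yl)oxy]benzaldehyde | O=Cc1ccc(OC(C)(C)C=C)cc1O
F3 | step 11 | 4-{(2R)-3-hydroxy-2-[2-methoxy-4-(methoxymethoxy)phenyl]propyl}-3-methoxy-2-(3-methylbut-2-en-1-yl)phenyl pivalate | COc1cc(OCOC)ccc1[C@H](CO)Cc1ccc(OC(=O)C(C)(C)C)c(CC=C(C)C)c1OC
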